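**Ret­ro­syn­thet­ic overview**
1. Target ⇐ acetonide hydrolysis and C8 angeloylation of carbinol 18; 18 ⇐ C7–C8 bond formation by Ni/Cr-mediated (Nozaki–Hiyama–Kishi) addition of the complete ring half, alkenyl triflate 13, to side-chain aldehyde 17.
2. Enabling feature: the 2-substituted allylic carbinol C14H2=C7(–C6)–C8H(O), i.e. the exocyclic-methylene carbon C7 that links ring carbon C6 of the epoxycyclohexanone (C1–C6) to carbinol C8. This is the retron of an alkenyl-metal/aldehyde addition, and C7(OTf)=C14H2 is the enol triflate of a C6 acetyl group.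
3. Ring half 13 ⇐ (S)-carvone: its six ring carbons, C-methyl and ketone become C1–C6, C15 and C4=O. Ozonolysis cuts the isopropenyl C=C (its CH2 is lost, its methyl becomes C14). Oxygenation order: C5 (Rubottom), C1 (vinylogous Rubottom, then Mitsunobu inversion with angelic acid), C2/C3 (hydroxyl-directed epoxidation after directed reduction of C4), then C4 reoxidation.
4. Side-chain half 17 ⇐ (S)-α-hydroxy-γ-butyrolactone (C10 from the chiral pool; MeMgBr builds C11).
5. Ring order: the carbocycle is taken intact from carvone; the oxirane is closed in step 8; the dioxolane (step 12) is temporary and is opened in step 16.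

Key step: step 14

Remark on the chemistry (convention): ring atoms are numbered as in the target. C1 is the carbinol next to the epoxide, C2/C3 are the epoxide carbons (C3 bears the methyl), C4 is the ketone, C5 the carbinol next to the ketone, C6 bears the side chain C7(=C14H2)–C8–C9–C10–C11. β is the face of the C6 side chain, α the opposite face. In these terms the target is the 1β,5α,8S-tris-angelate, 2β,3β-epoxide, 10S,11-diol.

**Step 1**
Reactants: 1 (S)-(+)-carvone
Product: 3 5α-(tert-butyldimethylsilyloxy)carvone (5α-OTBS trans to the 6β-isopropenyl group), via TBS dienol ether 2 (not isolated)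
Conditions: LDA, THF, −78 °C; TBSOTf, −78 → 0 °C; then mCPBA, hexane/CH2Cl2, −15 °C
Reagents that add atoms: TBSOTf CC(C)(C)[Si](C)(C)OS(=O)(=O)C(F)(F)F; mCPBA OOC(=O)c1cccc(Cl)c1
Why: Rubottom oxidation: kinetic α′-deprotonation gives the cross-conjugated silyl dienol ether 2, whose C4=C5 enol-ether bond is epoxidised from the face opposite the adjacent C6 isopropenyl group, and 1,4-silyl shift of the silyloxy-oxirane gives the α-silyloxy ketone, so C5 is set α (trans to the C6 substituent).

**Step 2**
Reactants: 3 5α-(tert-butyldimethylsilyloxy)carvone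
Product: 4 6β-acetyl-5α-(tert-butyldimethylsilyloxy)-3-methylcyclohex-2-en-4-one
Conditions: O3, CH2Cl2/MeOH, −78 °C (Sudan III end point); Me2S, −78 °C → rt
Reagents that add atoms: ozone [O-][O+]=O
Why: Ozonolysis with reductive work-up: the electron-rich 1,1-disubstituted isopropenyl alkene reacts far faster than the electron-poor enone alkene, so only the exocyclic CH2 is excised and the chiral-pool stereocenter C6 is untouched.

**Step 3**
Reactants: 4 6β-acetyl-5α-(tert-butyldimethylsilyloxy)-3-methylcyclohex-2-en-4-one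
Product: 5 alkenyl triflate, 5α-(tert-butyldimethylsilyloxy)-3-methyl-6β-[1-(trifluoromethanesulfonyloxy)vinyl]cyclohex-2-en-4-one
Conditions: KHMDS (1.05 equiv), THF, −78 °C; PhNTf2, −78 → −20 °C
Reagents that add atoms: N-phenyl-bis(trifluoromethanesulfonimide) FC(F)(F)S(=O)(=O)N(c1ccccc1)S(=O)(=O)C(F)(F)F
Why: Kinetic enolate O-triflation: at −78 °C the hindered amide base removes a proton only from the unhindered acetyl CH3 (the ring α′-H at C5 is tertiary and shielded by the OTBS group, the C6 methine is hindered), and the triflimide traps the terminal enolate as the 1,1-disubstituted alkenyl triflate; no stereocenter is formed.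

**Step 4**
Reactants: 5 alkenyl triflate
Product: 7 1α-hydroxy enone (1α-hydroxy-5α-OTBS-3-methyl-6β-[1-(triflyloxy)vinyl]cyclohex-2-en-4-one), via TMS dienol ether 6 (not isolated)
Conditions: TMSOTf, Et3N, CH2Cl2, 0 °C → rt; DMDO, acetone, −78 → −30 °C; aq. citric acid, THF
Reagents that add atoms: dimethyldioxirane CC1(C)OO1; TMSOTf C[Si](C)(C)OS(=O)(=O)C(F)(F)F (its silyl group is present only in 6)
Why: Vinylogous Rubottom oxidation: with the α′ position blocked by the silyloxy group, soft enolisation gives the linear silyl dienol ether 6, the dioxirane epoxidises its terminal C1=C2 bond from the face opposite the adjacent C6 substituent, and collapse of the silyloxy epoxide plus acidic work-up gives the γ-hydroxy enone with C1–OH α (trans to the C6 substituent).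

**Step 5**
Reactants: 7 1α-hydroxy enone
Product: 8 1β-angeloyloxy-5α-(tert-butyldimethylsilyloxy)-3-methyl-6β-[1-(triflyloxy)vinyl]cyclohex-2-en-4-one
Conditions: angelic acid, PPh3, DIAD, toluene, 0 °C → rt
Reagents that add atoms: angelic acid C/C=C(/C)C(=O)O
Why: Mitsunobu reaction: the oxyphosphonium salt of the only free hydroxyl is displaced by angelate in an SN2 process, which inverts C1 to the required β configuration (cis to the C6 substituent) and installs the first angelate at the same time under neutral conditions that should keep the Z geometry.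

**Step 6**
Reactants: 8 1β-angeloyloxy 5α-OTBS enone
Product: 9 1β-angeloyloxy-5α-hydroxy-3-methyl-6β-[1-(triflyloxy)vinyl]cyclohex-2-en-4-one
Conditions: HF·pyridine, pyridine, THF, 0 °C → rt
Reagents that add atoms: none
Why: Fluoride desilylation: HF·pyridine cleaves the Si–O bond of the TBS ether while the alkenyl triflate and the angelate are inert; no stereocenter is touched.

**Step 7**
Reactants: 9 1β-angeloyloxy 5α-hydroxy enone
Product: 10 1β-angeloyloxy-3-methyl-6β-[1-(triflyloxy)vinyl]cyclohex-2-ene-4β,5α-diol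
Conditions: Me4NBH(OAc)3, MeCN/AcOH, −20 → 0 °C
Reagents that add atoms: none
Why: Hydroxyl-directed triacetoxyborohydride reduction (Saksena–Evans reduction): the C5 hydroxyl exchanges an acetate on boron and delivers hydride intramolecularly to the α face of the C4 carbonyl (1,2-reduction), so the temporary C4–OH is β (trans to C5–OH) whatever the ring conformation.

**Step 8**
Reactants: 10 allylic 4β,5α-diol
Product: 11 1β-angeloyloxy-2β,3β-epoxy-3-methyl-6β-[1-(triflyloxy)vinyl]cyclohexane-4β,5α-diol
Conditions: VO(acac)2 (5 mol %), t-BuOOH (decane), CH2Cl2, 0 °C → rt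
Reagents that add atoms: tert-butyl hydroperoxide CC(C)(C)OO
Why: Vanadium-catalysed hydroxyl-directed epoxidation of an allylic alcohol: the vanadate ester of the allylic 4β-OH delivers the peroxide oxygen to the same face of the C2=C3 bond, setting C2 and C3 (β-epoxide, cis to the C1 angelate and the C6 chain), while the electron-poor alkenyl triflate and angelate alkenes do not react.

**Step 9**
Reactants: 11 epoxy 4β,5α-diol
Product: 12 1β,5α-bis(angeloyloxy)-2β,3β-epoxy-3-methyl-6β-[1-(triflyloxy)vinyl]cyclohexan-4β-ol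
Conditions: angelic acid, 2,4,6-trichlorobenzoyl chloride, Et3N, toluene, rt; then 11, DMAP (cat.), 0 °C → rt
Reagents that add atoms: angelic acid C/C=C(/C)C(=O)O
Why: Yamaguchi esterification (mixed anhydride made in the flask, DMAP acyl transfer): the C5 hydroxyl should be acylated in preference to the C4 hydroxyl, which is neopentylic (next to the fully substituted epoxide carbon C3) and hydrogen-bonded to the cis oxirane oxygen; the mixed-anhydride method keeps the Z geometry and no stereocenter changes.

**Step 10**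
Reactants: 12 epoxy 4β-alcohol
Product: 13 ring-half alkenyl triflate, 1β,5α-bis(angeloyloxy)-2β,3β-epoxy-3-methyl-6β-[1-(triflyloxy)vinyl]cyclohexan-4-one
Conditions: Dess–Martin periodinane, CH2Cl2, 0 °C → rt
Reagents that add atoms: none
Why: Dess–Martin oxidation of the remaining secondary alcohol to the ketone under neutral, non-epimerising conditions; the temporary C4 stereocenter is removed.

**Step 11**
Reactants: 14 (S)-α-hydroxy-γ-butyrolactone
Product: 15 (3S)-4-methylpentane-1,3,4-triol
Conditions: MeMgBr (3.5 equiv), THF, 0 °C → rt; aq. NH4Cl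
Reagents that add atoms: methylmagnesium bromide C[Mg]Br
Why: Grignard addition to a lactone: after deprotonation of the hydroxyl, two methyl groups add to the lactone carbonyl to give the tertiary carbinol C11, and the C10 stereocenter comes unchanged from the chiral pool.

**Step 12**
Reactants: 15 (3S)-4-methylpentane-1,3,4-triol
Product: 16 2-[(4S)-2,2,5,5-tetramethyl-1,3-dioxolan-4-yl]ethan-1-ol
Conditions: 2,2-dimethoxypropane, PPTS (cat.), CH2Cl2, rt
Reagents that add atoms: 2,2-dimethoxypropane COC(C)(C)OC
Why: Acetal exchange (acetonide formation) under thermodynamic control: the five-membered dioxolane of the secondary/tertiary 1,2-diol is favoured over the six-membered 1,3-dioxane, leaving the primary hydroxyl free.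

**Step 13**
Reactants: 16 acetonide alcohol
Product: 17 2-[(4S)-2,2,5,5-tetramethyl-1,3-dioxolan-4-yl]acetaldehyde
Conditions: Dess–Martin periodinane, CH2Cl2, rt
Reagents that add atoms: none
Why: Dess–Martin oxidation of the primary alcohol to the aldehyde under neutral conditions that avoid β-elimination of the dioxolane oxygen.

**Step 14**
Reactants: 13 ring-half alkenyl triflate; 17 side-chain aldehyde
Product: 18 (8S)-carbinol (ring as in 13 with C7=C14H2 bonded to C8; free C8–OH; 10,11-acetonide)
Conditions: CrCl2 (4 equiv), chiral oxazoline–sulfonamide ligand (4.4 equiv, antipode matched to Re-face addition), Et3N (4.4 equiv), NiCl2 (5 mol %), THF/MeCN, rt; aq. sodium serinate work-up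
Reagents that add atoms: none
Why: Nozaki–Hiyama–Kishi reaction: Ni(0) inserts into the C7–OTf bond of 13, the alkenyl group is passed to Cr(III), and the alkenylchromium(III) adds to the aldehyde carbon C8 of 17, forming the C7–C8 bond and a chromium alkoxide that is hydrolysed on work-up. The closest precedent is the Ni/Cr coupling of 2-substituted alkenyl triflates and iodides with aldehydes, including its ligand-controlled asymmetric version for 1,1-disubstituted allylic alcohols. No ring is closed in this step. The new stereocenter C8 is set S by Re-face attack, controlled by the chiral chromium ligand (antipode to be confirmed on a model aldehyde) and reinforced by the C10 dioxolane oxygen (1,3-anti polar model for β-alkoxy aldehydes). The step needs chemoselectivity for the aldehyde over the C4 ketone, the two angelate carbonyls and the oxirane; this rests on the low nucleophilicity of alkenylchromium(III), which adds to aldehydes far faster than to ketones, and on the absence of protic solvent or acid that would promote Cr(II) reduction of the epoxy ketone. One operation thus unites the two fully oxidised halves into the complete C15 skeleton with all seven stereocenters and the exocyclic methylene in place.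

**Step 15**
Reactants: 18 (8S)-carbinol
Product: 19 1β,5α,8S-tris(angeloyloxy) 10,11-acetonide
Conditions: angelic acid, 2,4,6-trichlorobenzoyl chloride, Et3N, toluene, rt; then 18, DMAP, 40 °C
Reagents that add atoms: angelic acid C/C=C(/C)C(=O)O
Why: Yamaguchi esterification of the only free hydroxyl (allylic C8–OH), with retention at C8 and at the angelate double bond.

**Step 16**
Reactants: 19 tris-angelate acetonide
Product: 20 CNP0210092.1
Conditions: AcOH/H2O/THF (3:1:1), 40 °C
Reagents that add atoms: none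
Why: Acid-catalysed acetal hydrolysis: mild aqueous acetic acid should cleave the dioxolane to the 10,11-diol, while the α-keto epoxide (deactivated toward acid opening by the adjacent carbonyl) and the three angelates are kept.

**Compound list**
1 | (S)-(+)-carvone, (5S)-2-methyl-5-(prop-1-en-2-yl)cyclohex-2-en-1-one | C=C(C)[C@H]1CC=C(C)C(=O)C1 | starting material
2 | cross-conjugated TBS dienol ether of 1 (C4(OTBS)=C5 and C2=C3) | C=C(C)[C@H]1CC=C(C)C(O[Si](C)(C)C(C)(C)C)=C1 | intermediate
3 | 5α-(tert-butyldimethylsilyloxy)carvone (OTBS trans to the 6β-isopropenyl group) | C=C(C)[C@H]1CC=C(C)C(=O)[C@@H]1O[Si](C)(C)C(C)(C)C | intermediate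
4 | 6β-acetyl-5α-(tert-butyldimethylsilyloxy)-3-methylcyclohex-2-en-4-one | CC(=O)[C@H]1CC=C(C)C(=O)[C@@H]1O[Si](C)(C)C(C)(C)C | intermediate
5 | alkenyl triflate: 5α-OTBS-3-methyl-6β-[1-(triflyloxy)vinyl]cyclohex-2-en-4-one | C=C(OS(=O)(=O)C(F)(F)F)[C@H]1CC=C(C)C(=O)[C@@H]1O[Si](C)(C)C(C)(C)C | intermediate
6 | linear TMS dienol ether of 5 (C4(OTMS)=C3 and C1=C2) | C=C(OS(=O)(=O)C(F)(F)F)[C@H]1C=CC(C)=C(O[Si](C)(C)C)[C@@H]1O[Si](C)(C)C(C)(C)C | intermediate
7 | 1α-hydroxy-5α-OTBS-3-methyl-6β-[1-(triflyloxy)vinyl]cyclohex-2-en-4-one | C=C(OS(=O)(=O)C(F)(F)F)[C@H]1[C@H](O)C=C(C)C(=O)[C@@H]1O[Si](C)(C)C(C)(C)C | intermediate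
8 | 1β-angeloyloxy-5α-OTBS-3-methyl-6β-[1-(triflyloxy)vinyl]cyclohex-2-en-4-one | C=C(OS(=O)(=O)C(F)(F)F)[C@H]1[C@@H](OC(=O)/C(C)=C\C)C=C(C)C(=O)[C@@H]1O[Si](C)(C)C(C)(C)C | intermediate
9 | 1β-angeloyloxy-5α-hydroxy-3-methyl-6β-[1-(triflyloxy)vinyl]cyclohex-2-en-4-one | C=C(OS(=O)(=O)C(F)(F)F)[C@H]1[C@@H](OC(=O)/C(C)=C\C)C=C(C)C(=O)[C@@H]1O | intermediate
10 | 1β-angeloyloxy-3-methyl-6β-[1-(triflyloxy)vinyl]cyclohex-2-ene-4β,5α-diol | C=C(OS(=O)(=O)C(F)(F)F)[C@H]1[C@@H](OC(=O)/C(C)=C\C)C=C(C)[C@@H](O)[C@@H]1O | intermediate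
11 | 1β-angeloyloxy-2β,3β-epoxy-3-methyl-6β-[1-(triflyloxy)vinyl]cyclohexane-4β,5α-diol | C=C(OS(=O)(=O)C(F)(F)F)[C@H]1[C@@H](OC(=O)/C(C)=C\C)[C@H]2O[C@@]2(C)[C@@H](O)[C@@H]1O | intermediate
12 | 1β,5α-bis(angeloyloxy)-2β,3β-epoxy-3-methyl-6β-[1-(triflyloxy)vinyl]cyclohexan-4β-ol | C=C(OS(=O)(=O)C(F)(F)F)[C@H]1[C@@H](OC(=O)/C(C)=C\C)[C@H]2O[C@@]2(C)[C@@H](O)[C@@H]1OC(=O)/C(C)=C\C | intermediate
13 | ring-half alkenyl triflate: 1β,5α-bis(angeloyloxy)-2β,3β-epoxy-3-methyl-6β-[1-(triflyloxy)vinyl]cyclohexan-4-one | C=C(OS(=O)(=O)C(F)(F)F)[C@H]1[C@@H](OC(=O)/C(C)=C\C)[C@H]2O[C@@]2(C)C(=O)[C@@H]1OC(=O)/C(C)=C\C | intermediate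
14 | (S)-α-hydroxy-γ-butyrolactone, (3S)-3-hydroxyoxolan-2-one | O[C@H]1CCOC1=O | starting material
15 | (3S)-4-methylpentane-1,3,4-triol | OCC[C@H](O)C(C)(C)O | intermediate
16 | 2-[(4S)-2,2,5,5-tetramethyl-1,3-dioxolan-4-yl]ethan-1-ol | OCC[C@@H]1OC(C)(C)OC1(C)C | intermediate
17 | 2-[(4S)-2,2,5,5-tetramethyl-1,3-dioxolan-4-yl]acetaldehyde | O=CC[C@@H]1OC(C)(C)OC1(C)C | intermediate
18 | (8S)-carbinol: 1β,5α-bis(angeloyloxy)-2β,3β-epoxy-4-oxo ring, C7=C14H2, 8S-OH, 10S,11-acetonide | C=C([C@H]1[C@@H](OC(=O)/C(C)=C\C)[C@H]2O[C@@]2(C)C(=O)[C@@H]1OC(=O)/C(C)=C\C)[C@H](C[C@@H]3OC(C)(C)OC3(C)C)O | intermediate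
19 | 1β,5α,8S-tris(angeloyloxy) 10S,11-acetonide | C=C([C@H]1[C@@H](OC(=O)/C(C)=C\C)[C@H]2O[C@@]2(C)C(=O)[C@@H]1OC(=O)/C(C)=C\C)[C@H](C[C@@H]3OC(C)(C)OC3(C)C)OC(=O)/C(C)=C\C | intermediate
20 | CNP0210092.1 | C=C([C@H]1[C@@H](OC(=O)/C(C)=C\C)[C@H]2O[C@@]2(C)C(=O)[C@@H]1OC(=O)/C(C)=C\C)[C@H](C[C@H](O)C(C)(C)O)OC(=O)/C(C)=C\C | target

**Totals and risks**
Total step count: 16. Longest linear sequence: 13 (steps 1–10, then 14–16).

Steps most likely to fail:

1. Step 14. Single-electron reduction of the α,β-epoxy ketone or of the α-acyloxy ketone by Cr(II) (reductive opening of the oxirane, loss of the C5 angelate) may compete with the slow nickel activation of the hindered alkenyl triflate, and Re-face control at C8 may be incomplete. Fallback: carry out the union one oxidation level lower. Setting out from 12, silylation (TESOTf, 2,6-lutidine, CH2Cl2, −78 °C) gives the 4β-triethylsilyl ether F1. Ni/Cr coupling of F1 with 17 under the conditions of step 14, now with no ketone and only an unactivated epoxide in the molecule, gives the C8 carbinol F2. Yamaguchi angeloylation as in step 15 gives the tris-angelate silyl ether F3. HF·pyridine removes the triethylsilyl group and gives the C4 alcohol F4. Dess–Martin oxidation of F4 then gives 19, where the route is rejoined.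

2. Step 5. The SN2 displacement at the hindered γ-carbinol, cis to the C6 substituent, may be too slow with the weakly acidic angelic acid, so that elimination toward the cross-conjugated dienone (and aromatisation) or phosphine-induced Z-to-E isomerisation of the acid takes over. Fallback: separate the inversion from the delivery of the angelate. Setting out from 7, a Mitsunobu reaction with the more acidic 4-nitrobenzoic acid (PPh3, DIAD, toluene) gives the inverted 1β-(4-nitrobenzoate) F5. Methanolysis (K2CO3, MeOH, 0 °C) gives the 1β-alcohol F6. Yamaguchi angeloylation under the conditions of step 9 then gives 8, where the route is rejoined.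

3. Step 4. Enolisation may take place at the wrong position (α′ C5–H instead of γ C1–H), the dioxirane may attack the C3=C4 enol-ether bond instead of C1=C2, or the facial selectivity at C1 may be poor. Fallback: replace the enol-ether chemistry by C–H oxidation and carbonyl reduction. Setting out from 5, allylic oxidation of the C1 methylene (Rh2(cap)4 cat., t-BuOOH, K2CO3, CH2Cl2) gives the ene-1,4-dione F7. Luche reduction with one equivalent of NaBH4 (CeCl3·7H2O, MeOH, −78 °C) should reduce only the less hindered C1 carbonyl (C4 is flanked by the C3 methyl and the C5 silyl ether) by axial hydride attack. This gives 7, where the route is rejoined.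

**Further compounds**
F1 | step 14 | 4β-triethylsilyl ether of 12 | C=C(OS(=O)(=O)C(F)(F)F)[C@H]1[C@@H](OC(=O)/C(C)=C\C)[C@H]2O[C@@]2(C)[C@@H](O[Si](CC)(CC)CC)[C@@H]1OC(=O)/C(C)=C\C
F2 | step 14 | (8S)-carbinol with 4β-OTES | C=C([C@H]1[C@@H](OC(=O)/C(C)=C\C)[C@H]2O[C@@]2(C)[C@@H](O[Si](CC)(CC)CC)[C@@H]1OC(=O)/C(C)=C\C)[C@H](C[C@@H]3OC(C)(C)OC3(C)C)O
F3 | step 14 | 1β,5α,8S-tris-angelate with 4β-OTES | C=C([C@H]1[C@@H](OC(=O)/C(C)=C\C)[C@H]2O[C@@]2(C)[C@@H](O[Si](CC)(CC)CC)[C@@H]1OC(=O)/C(C)=C\C)[C@H](C[C@@H]3OC(C)(C)OC3(C)C)OC(=O)/C(C)=C\C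
F4 | step 14 | 1β,5α,8S-tris-angelate 4β-alcohol | C=C([C@H]1[C@@H](OC(=O)/C(C)=C\C)[C@H]2O[C@@]2(C)[C@@H](O)[C@@H]1OC(=O)/C(C)=C\C)[C@H](C[C@@H]3OC(C)(C)OC3(C)C)OC(=O)/C(C)=C\C
F5 | step 5 | 1β-(4-nitrobenzoyloxy)-5α-OTBS enone | C=C(OS(=O)(=O)C(F)(F)F)[C@H]1[C@@H](OC(=O)c2ccc(cc2)[N+](=O)[O-])C=C(C)C(=O)[C@@H]1O[Si](C)(C)C(C)(C)C
F6 | step 5 | 1β-hydroxy-5α-OTBS enone | C=C(OS(=O)(=O)C(F)(F)F)[C@H]1[C@@H](O)C=C(C)C(=O)[C@@H]1O[Si](C)(C)C(C)(C)C
F7 | step 4 | 5α-OTBS-3-methyl-6β-[1-(triflyloxy)vinyl]cyclohex-2-ene-1,4-dione | C=C(OS(=O)(=O)C(F)(F)F)[C@H]1C(=O)C=C(C)C(=O)[C@@H]1O[Si](C)(C)C(C)(C)C
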